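Rings are numbered 1 (2,4,6-trihydroxyphenyl end) to 10 (3,4,5-trihydroxyphenyl end); all 26 hydroxyls are carried as methyl ethers and freed last.
The retrosynthesis cuts five diaryl ether bonds: the ring 1 oxygen to C1 of ring 2, and the C2 oxygens of rings 3, 5, 7 and 9 to C1 of rings 4, 6, 8 and 10. Each joins a hindered phenol oxygen to a ring carbon lying between two CH groups, and the cuts leave ring 1, ring 10 and four copies of one two-ring boronic acid.
Rings 3, 5, 7 and 9 each carry five contiguous oxygens (C1 aryloxy from the preceding ring, C2 aryloxy to the next ring, C3 to C5 hydroxyls) and a single CH (C6). C2 to C5 map onto the four carbons of dimethyl squarate and C1/C6 onto a 1-aryloxyvinyl unit, so this ring is cut at C5–C6.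
Forward, 2,6-dimethoxyphenol (the future rings 2, 4, 6, 8) becomes an alpha-stannyl vinyl ether, is added to dimethyl squarate, and the cyclobutenone is ring-expanded to the pentaoxygenated ring with its C2 oxygen silylated and its C5 oxygen free. Methylation and C–H borylation para to the ether oxygen complete the building block.
The block is coupled four times in a row (ring 1 phenol first, desilylation between couplings), ring 10 is added, and the methyl ethers are cleaved.
The target has no stereocentre; the only stereogenic carbon on the way (C4 of the cyclobutenone, racemic) is erased in the ring expansion.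

Key step: step 5

Remark on the chemistry: the terminal aryl ethynyl ether made in step 2 is assumed to be stable enough in cold solution for immediate use; it is not stored.
Remark on names: "O-methylated rings 1–n" means the first n rings of the target joined as in the target, with every oxygen that is a hydroxyl in the target present as a methyl ether; the C2 oxygen of the last ring (the one that carries the next ring in the target) is named separately.

Step 1
Reactants: 1 2,6-dimethoxyphenol; 2 trichloroethylene
Product: 4 2-{[(E)-1,2-dichloroethenyl]oxy}-1,3-dimethoxybenzene, via dichloroacetylene 3 (not isolated)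
Conditions: K2CO3 (2 equiv), DMF, 70 °C
Reagents that add atoms: none
Why: Base-induced loss of HCl from trichloroethylene gives dichloroacetylene, to which the phenoxide adds in anti fashion (the standard synthesis of aryl (E)-1,2-dichlorovinyl ethers), and the two ortho methoxy groups do not block attack through oxygen.

Step 2
Reactants: 4 2-{[(E)-1,2-dichloroethenyl]oxy}-1,3-dimethoxybenzene
Product: 7 2-(ethynyloxy)-1,3-dimethoxybenzene, via chloroethynyl ether 5 (not isolated), via lithium acetylide 6 (not isolated)
Conditions: n-BuLi (2.3 equiv), THF, −78 → −40 °C; then H2O, −78 °C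
Reagents that add atoms: none
Why: Vinyl deprotonation and loss of LiCl give the chloroalkyne, chlorine–lithium exchange with the second equivalent gives the lithium acetylide, and water protonates it (the known dichlorovinyl ether to ynol ether conversion), while the anisole-type ring C–H bonds are not metalated at −78 °C.

Step 3
Reactants: 7 2-(ethynyloxy)-1,3-dimethoxybenzene
Product: 8 tributyl[1-(2,6-dimethoxyphenoxy)ethenyl]stannane
Conditions: Bu3SnH (1.1 equiv), Pd(PPh3)4 (2 mol %), THF, 0 °C → rt
Reagents that add atoms: tributyltin hydride, CCCC[SnH](CCCC)CCCC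
Why: Hydrostannation of 1-alkoxyalkynes under zerovalent palladium catalysis is a syn addition that places tin on the oxygen-bearing carbon, which here should give the 1-(aryloxy)vinylstannane.

Step 4
Reactants: 8 tributyl[1-(2,6-dimethoxyphenoxy)ethenyl]stannane; 9 dimethyl squarate
Product: 12 4-[(tert-butyldimethylsilyl)oxy]-4-[1-(2,6-dimethoxyphenoxy)ethenyl]-2,3-dimethoxycyclobut-2-en-1-one (racemic), via vinyllithium 10 (not isolated), via lithium alkoxide 11 (not isolated)
Conditions: n-BuLi (1.0 equiv), THF, −78 °C; cannulated into 9, THF, −78 °C; then TBSOTf (1.2 equiv), 2,6-lutidine, −78 → −40 °C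
Reagents that add atoms: tert-butyldimethylsilyl trifluoromethanesulfonate, CC(C)(C)[Si](C)(C)OS(=O)(=O)C(F)(F)F
Why: Tin–lithium exchange outruns any ring metalation and gives the alpha-(aryloxy)vinyllithium, which adds 1,2 to one carbonyl of the squarate ester at −78 °C (standard squarate chemistry), and the tertiary lithium alkoxide is O-silylated by the silyl triflate before it can ring-open.

Step 5
Reactants: 12 4-[(tert-butyldimethylsilyl)oxy]-4-[1-(2,6-dimethoxyphenoxy)ethenyl]-2,3-dimethoxycyclobut-2-en-1-one
Product: 15 4-[(tert-butyldimethylsilyl)oxy]-5-(2,6-dimethoxyphenoxy)-2,3-dimethoxyphenol, via dienylketene 13 (not isolated), via cyclohexadienone 14 (not isolated)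
Conditions: toluene (0.02 M, degassed), 110 °C
Reagents that add atoms: none
Why: Heating should open the cyclobutenone by four-electron conrotatory cleavage of the C1–C4 bond to the (Z)-dienylketene 13, whose ketene carbon and vinyl CH2 terminus then join (the C5–C6 bond of the pentaoxygenated ring) to give cyclohexadienone 14, and enolisation of its CH2–C=O unit gives the phenol. The closest known reaction type is the thermal ring expansion of 4-alkenyl-4-hydroxy- and 4-siloxycyclobutenones derived from squarate esters to hydroquinones and their monoethers (Moore rearrangement). The one ring formed closes by a six-electron disrotatory electrocyclisation of a triene in which the ketene C=C is the terminal double bond. No stereocentre is created, and the racemic C4 of 12 becomes an sp2 carbon. The step needs the vinyl group to turn inward on ring opening, which the strongly donating siloxy group secures by its own preference for outward rotation. It also needs the two phenolic oxygens to remain distinguishable, which the connectivity secures: the silyl group stays on the oxygen flanked by the aryloxy group, and the ketene oxygen appears as the only free hydroxyl, next to the CH.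

Step 6
Reactants: 15 4-[(tert-butyldimethylsilyl)oxy]-5-(2,6-dimethoxyphenoxy)-2,3-dimethoxyphenol
Product: 16 tert-butyl[6-(2,6-dimethoxyphenoxy)-2,3,4-trimethoxyphenoxy]dimethylsilane
Conditions: MeI (3 equiv), K2CO3, dry acetone, 45 °C
Reagents that add atoms: iodomethane, CI
Why: Williamson methylation of the single free phenol (the C5 oxygen of the new ring) runs under mild carbonate conditions that should leave the doubly ortho-flanked aryl silyl ether untouched.

Step 7
Reactants: 16 tert-butyl[6-(2,6-dimethoxyphenoxy)-2,3,4-trimethoxyphenoxy]dimethylsilane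
Product: 18 [4-({2-[(tert-butyldimethylsilyl)oxy]-3,4,5-trimethoxyphenyl}oxy)-3,5-dimethoxyphenyl]boronic acid, via pinacol boronate 17 (not isolated)
Conditions: [Ir(cod)OMe]2 (1.5 mol %), 4,4′-di-tert-butyl-2,2′-bipyridine (3 mol %), B2pin2 (0.6 equiv), THF, 80 °C; then NaIO4 (3 equiv), NH4OAc, acetone–H2O, rt
Reagents that add atoms: bis(pinacolato)diboron, CC1(C)OB(OC1(C)C)B1OC(C)(C)C(C)(C)O1; water, O
Why: Iridium-catalysed aromatic C–H borylation is governed by sterics, and 16 has only one aromatic C–H without an ortho substituent (para to the ether oxygen of the dimethoxyphenoxy ring, between two CH), after which periodate cleaves the pinacol ester to the boronic acid in the same flask.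

Step 8
Reactants: 19 2,4,6-trimethoxyphenol; 18 [4-({2-[(tert-butyldimethylsilyl)oxy]-3,4,5-trimethoxyphenyl}oxy)-3,5-dimethoxyphenyl]boronic acid
Product: 20 tert-butyl{6-[2,6-dimethoxy-4-(2,4,6-trimethoxyphenoxy)phenoxy]-2,3,4-trimethoxyphenoxy}dimethylsilane (O-methylated rings 1–3 trimer silylated at the ring 3 C2 oxygen)
Conditions: 18 (1.5 equiv), Cu(OAc)2 (1.0 equiv), pyridine (5 equiv), 4 Å molecular sieves, CH2Cl2, dry air, rt
Reagents that add atoms: none
Why: In this Chan–Lam coupling the arylboronic acid transmetalates to divalent copper, the phenoxide binds, and C–O reductive elimination from trivalent copper gives the diaryl ether while air returns copper to the divalent state; the boron-bearing carbon lies between two CH groups, 2,6-disubstituted phenols are known partners, and the para methoxy group of 19 blocks oxidative phenol coupling.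

Step 9
Reactants: 20 O-methylated rings 1–3 trimer silylated at the ring 3 C2 oxygen
Product: 21 6-[2,6-dimethoxy-4-(2,4,6-trimethoxyphenoxy)phenoxy]-2,3,4-trimethoxyphenol (O-methylated rings 1–3 trimer with free ring 3 C2 hydroxyl)
Conditions: TBAF (1.1 equiv), AcOH (1.1 equiv), THF, 0 °C, argon
Reagents that add atoms: none
Why: Fluoride cleaves the aryl silyl ether selectively, the acetic acid buffer keeps the electron-rich phenoxide from air oxidation, and methyl and diaryl ethers are inert.

Step 10
Reactants: 21 O-methylated rings 1–3 trimer with free ring 3 C2 hydroxyl; 18 the boronic acid of step 7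
Product: 22 O-methylated rings 1–5 pentamer silylated (tert-butyldimethylsilyl) at the ring 5 C2 oxygen
Conditions: 18 (2 equiv), Cu(OAc)2 (1.0 equiv), pyridine (5 equiv), 4 Å molecular sieves, CH2Cl2, dry air, rt
Reagents that add atoms: none
Why: The same Chan–Lam coupling joins the ring 3 C2 oxygen, flanked by an aryloxy and a methoxy group, to the unhindered boron-bearing carbon that becomes C1 of ring 4, and the silyl ether of 18 keeps the block from coupling with itself.

Step 11
Reactants: 22 O-methylated rings 1–5 pentamer silylated at the ring 5 C2 oxygen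
Product: 23 O-methylated rings 1–5 pentamer with free ring 5 C2 hydroxyl
Conditions: TBAF (1.1 equiv), AcOH (1.1 equiv), THF, 0 °C, argon
Reagents that add atoms: none
Why: Buffered fluoride desilylation as in step 9 should free only the ring 5 C2 phenol.

Step 12
Reactants: 23 O-methylated rings 1–5 pentamer with free ring 5 C2 hydroxyl; 18 the boronic acid of step 7
Product: 24 O-methylated rings 1–7 heptamer silylated (tert-butyldimethylsilyl) at the ring 7 C2 oxygen
Conditions: 18 (2 equiv), Cu(OAc)2 (1.0 equiv), pyridine (5 equiv), 4 Å molecular sieves, CH2Cl2, dry air, rt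
Reagents that add atoms: none
Why: This repeats the Chan–Lam coupling of step 10 on the next homologue, whose reacting phenol has the same local environment, so the same reactivity is expected.

Step 13
Reactants: 24 O-methylated rings 1–7 heptamer silylated at the ring 7 C2 oxygen
Product: 25 O-methylated rings 1–7 heptamer with free ring 7 C2 hydroxyl
Conditions: TBAF (1.1 equiv), AcOH (1.1 equiv), THF, 0 °C, argon
Reagents that add atoms: none
Why: Buffered fluoride desilylation as in step 9 should free only the ring 7 C2 phenol.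

Step 14
Reactants: 25 O-methylated rings 1–7 heptamer with free ring 7 C2 hydroxyl; 18 the boronic acid of step 7
Product: 26 O-methylated rings 1–9 nonamer silylated (tert-butyldimethylsilyl) at the ring 9 C2 oxygen
Conditions: 18 (2 equiv), Cu(OAc)2 (1.0 equiv), pyridine (5 equiv), 4 Å molecular sieves, CH2Cl2, dry air, rt
Reagents that add atoms: none
Why: This is the fourth use of the Chan–Lam coupling of step 10, again between a phenol of unchanged local environment and the unhindered boron-bearing carbon, now the future C1 of ring 8.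

Step 15
Reactants: 26 O-methylated rings 1–9 nonamer silylated at the ring 9 C2 oxygen
Product: 27 O-methylated rings 1–9 nonamer with free ring 9 C2 hydroxyl
Conditions: TBAF (1.1 equiv), AcOH (1.1 equiv), THF, 0 °C, argon
Reagents that add atoms: none
Why: Buffered fluoride desilylation as in step 9 should free only the ring 9 C2 phenol.

Step 16
Reactants: 27 O-methylated rings 1–9 nonamer with free ring 9 C2 hydroxyl; 28 (3,4,5-trimethoxyphenyl)boronic acid
Product: 29 hexacosa-O-methyl ether of the target (O-methylated rings 1–10 decamer)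
Conditions: 28 (3 equiv), Cu(OAc)2 (1.0 equiv), pyridine (5 equiv), 4 Å molecular sieves, CH2Cl2, dry air, rt
Reagents that add atoms: none
Why: Chan–Lam coupling with this electron-rich boronic acid, whose boron-bearing carbon again lies between two CH groups, should put ring 10 on the ring 9 C2 oxygen.

Step 17
Reactants: 29 hexacosa-O-methyl ether of the target
Product: 30 CNP0255890.0 (rings 1–10 decamer with all 26 hydroxyls free)
Conditions: BBr3 (80 equiv), CH2Cl2, −78 °C → rt; MeOH then H2O, 0 °C, argon
Reagents that add atoms: none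
Why: BBr3 cleaves aryl methyl ethers through O–B coordination and bromide attack at methyl while diaryl ether bonds are not touched, and hydrolysis of the aryl borates releases the polyphenol.

Compound list
1 | 2,6-dimethoxyphenol | COc1cccc(OC)c1O | starting material
2 | trichloroethylene | ClC=C(Cl)Cl | starting material
3 | dichloroacetylene | ClC#CCl | intermediate (not isolated)
4 | 2-{[(E)-1,2-dichloroethenyl]oxy}-1,3-dimethoxybenzene | COc1cccc(OC)c1O/C(Cl)=C\Cl | intermediate
5 | 2-[(chloroethynyl)oxy]-1,3-dimethoxybenzene | COc1cccc(OC)c1OC#CCl | intermediate (not isolated)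
6 | [(2,6-dimethoxyphenoxy)ethynyl]lithium | COc1cccc(OC)c1OC#C[Li] | intermediate (not isolated)
7 | 2-(ethynyloxy)-1,3-dimethoxybenzene | COc1cccc(OC)c1OC#C | intermediate
8 | tributyl[1-(2,6-dimethoxyphenoxy)ethenyl]stannane | CCCC[Sn](CCCC)(CCCC)C(=C)Oc1c(OC)cccc1OC | intermediate
9 | dimethyl squarate (3,4-dimethoxycyclobut-3-ene-1,2-dione) | COC1=C(OC)C(=O)C1=O | starting material
10 | [1-(2,6-dimethoxyphenoxy)ethenyl]lithium | [Li]C(=C)Oc1c(OC)cccc1OC | intermediate (not isolated)
11 | lithium 1-[1-(2,6-dimethoxyphenoxy)ethenyl]-2,3-dimethoxy-4-oxocyclobut-2-en-1-olate (racemic) | COC1=C(OC)C([O-])(C(=C)Oc2c(OC)cccc2OC)C1=O.[Li+] | intermediate (not isolated)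
12 | 4-[(tert-butyldimethylsilyl)oxy]-4-[1-(2,6-dimethoxyphenoxy)ethenyl]-2,3-dimethoxycyclobut-2-en-1-one (racemic) | COC1=C(OC)C(O[Si](C)(C)C(C)(C)C)(C(=C)Oc2c(OC)cccc2OC)C1=O | intermediate
13 | (3Z)-4-[(tert-butyldimethylsilyl)oxy]-5-(2,6-dimethoxyphenoxy)-2,3-dimethoxyhexa-1,3,5-trien-1-one | O=C=C(OC)/C(OC)=C(\C(=C)Oc1c(OC)cccc1OC)O[Si](C)(C)C(C)(C)C | intermediate (not isolated)
14 | 4-[(tert-butyldimethylsilyl)oxy]-5-(2,6-dimethoxyphenoxy)-2,3-dimethoxycyclohexa-2,4-dien-1-one | COC1=C(OC)C(O[Si](C)(C)C(C)(C)C)=C(Oc2c(OC)cccc2OC)CC1=O | intermediate (not isolated)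
15 | 4-[(tert-butyldimethylsilyl)oxy]-5-(2,6-dimethoxyphenoxy)-2,3-dimethoxyphenol | COc1cccc(OC)c1Oc1cc(O)c(OC)c(OC)c1O[Si](C)(C)C(C)(C)C | intermediate
16 | tert-butyl[6-(2,6-dimethoxyphenoxy)-2,3,4-trimethoxyphenoxy]dimethylsilane | COc1cccc(OC)c1Oc1cc(OC)c(OC)c(OC)c1O[Si](C)(C)C(C)(C)C | intermediate
17 | tert-butyl{6-[2,6-dimethoxy-4-(4,4,5,5-tetramethyl-1,3,2-dioxaborolan-2-yl)phenoxy]-2,3,4-trimethoxyphenoxy}dimethylsilane | COc1cc(B2OC(C)(C)C(C)(C)O2)cc(OC)c1Oc1cc(OC)c(OC)c(OC)c1O[Si](C)(C)C(C)(C)C | intermediate (not isolated)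
18 | [4-({2-[(tert-butyldimethylsilyl)oxy]-3,4,5-trimethoxyphenyl}oxy)-3,5-dimethoxyphenyl]boronic acid | COc1cc(B(O)O)cc(OC)c1Oc1cc(OC)c(OC)c(OC)c1O[Si](C)(C)C(C)(C)C | intermediate
19 | 2,4,6-trimethoxyphenol | COc1cc(OC)c(O)c(OC)c1 | starting material
20 | tert-butyl{6-[2,6-dimethoxy-4-(2,4,6-trimethoxyphenoxy)phenoxy]-2,3,4-trimethoxyphenoxy}dimethylsilane (O-methylated rings 1–3 trimer, ring 3 C2 silyl ether) | COc1cc(OC)c(Oc2cc(OC)c(Oc3cc(OC)c(OC)c(OC)c3O[Si](C)(C)C(C)(C)C)c(OC)c2)c(OC)c1 | intermediate
21 | 6-[2,6-dimethoxy-4-(2,4,6-trimethoxyphenoxy)phenoxy]-2,3,4-trimethoxyphenol (O-methylated rings 1–3 trimer, free ring 3 C2 hydroxyl) | COc1cc(OC)c(Oc2cc(OC)c(Oc3cc(OC)c(OC)c(OC)c3O)c(OC)c2)c(OC)c1 | intermediate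
22 | O-methylated rings 1–5 pentamer, ring 5 C2 tert-butyldimethylsilyl ether | COc1cc(OC)c(Oc2cc(OC)c(Oc3cc(OC)c(OC)c(OC)c3Oc3cc(OC)c(Oc4cc(OC)c(OC)c(OC)c4O[Si](C)(C)C(C)(C)C)c(OC)c3)c(OC)c2)c(OC)c1 | intermediate
23 | O-methylated rings 1–5 pentamer, free ring 5 C2 hydroxyl | COc1cc(OC)c(Oc2cc(OC)c(Oc3cc(OC)c(OC)c(OC)c3Oc3cc(OC)c(Oc4cc(OC)c(OC)c(OC)c4O)c(OC)c3)c(OC)c2)c(OC)c1 | intermediate
24 | O-methylated rings 1–7 heptamer, ring 7 C2 tert-butyldimethylsilyl ether | COc1cc(OC)c(Oc2cc(OC)c(Oc3cc(OC)c(OC)c(OC)c3Oc3cc(OC)c(Oc4cc(OC)c(OC)c(OC)c4Oc4cc(OC)c(Oc5cc(OC)c(OC)c(OC)c5O[Si](C)(C)C(C)(C)C)c(OC)c4)c(OC)c3)c(OC)c2)c(OC)c1 | intermediate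
25 | O-methylated rings 1–7 heptamer, free ring 7 C2 hydroxyl | COc1cc(OC)c(Oc2cc(OC)c(Oc3cc(OC)c(OC)c(OC)c3Oc3cc(OC)c(Oc4cc(OC)c(OC)c(OC)c4Oc4cc(OC)c(Oc5cc(OC)c(OC)c(OC)c5O)c(OC)c4)c(OC)c3)c(OC)c2)c(OC)c1 | intermediate
26 | O-methylated rings 1–9 nonamer, ring 9 C2 tert-butyldimethylsilyl ether | COc1cc(OC)c(Oc2cc(OC)c(Oc3cc(OC)c(OC)c(OC)c3Oc3cc(OC)c(Oc4cc(OC)c(OC)c(OC)c4Oc4cc(OC)c(Oc5cc(OC)c(OC)c(OC)c5Oc5cc(OC)c(Oc6cc(OC)c(OC)c(OC)c6O[Si](C)(C)C(C)(C)C)c(OC)c5)c(OC)c4)c(OC)c3)c(OC)c2)c(OC)c1 | intermediate
27 | O-methylated rings 1–9 nonamer, free ring 9 C2 hydroxyl | COc1cc(OC)c(Oc2cc(OC)c(Oc3cc(OC)c(OC)c(OC)c3Oc3cc(OC)c(Oc4cc(OC)c(OC)c(OC)c4Oc4cc(OC)c(Oc5cc(OC)c(OC)c(OC)c5Oc5cc(OC)c(Oc6cc(OC)c(OC)c(OC)c6O)c(OC)c5)c(OC)c4)c(OC)c3)c(OC)c2)c(OC)c1 | intermediate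
28 | (3,4,5-trimethoxyphenyl)boronic acid | COc1cc(B(O)O)cc(OC)c1OC | starting material
29 | hexacosa-O-methyl ether of the target (O-methylated rings 1–10 decamer) | COc1cc(OC)c(Oc2cc(OC)c(Oc3cc(OC)c(OC)c(OC)c3Oc3cc(OC)c(Oc4cc(OC)c(OC)c(OC)c4Oc4cc(OC)c(Oc5cc(OC)c(OC)c(OC)c5Oc5cc(OC)c(Oc6cc(OC)c(OC)c(OC)c6Oc6cc(OC)c(OC)c(OC)c6)c(OC)c5)c(OC)c4)c(OC)c3)c(OC)c2)c(OC)c1 | intermediate
30 | CNP0255890.0 (rings 1–10 decamer, 26 free hydroxyls, no stereocentre) | Oc1cc(O)c(Oc2cc(O)c(Oc3cc(O)c(O)c(O)c3Oc3cc(O)c(Oc4cc(O)c(O)c(O)c4Oc4cc(O)c(Oc5cc(O)c(O)c(O)c5Oc5cc(O)c(Oc6cc(O)c(O)c(O)c6Oc6cc(O)c(O)c(O)c6)c(O)c5)c(O)c4)c(O)c3)c(O)c2)c(O)c1 | target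

Total step count: 17
Longest linear sequence: 17 steps (from 1 to 30); the building block 18 made in steps 1–7 is used four times.

Steps most likely to fail

1. Step 10 (the same coupling recurs in steps 12 and 14, and in simpler form in steps 8 and 16). C–O bond formation at the doubly ortho-flanked, very electron-rich phenol may be slow, so that oxidation of the phenol by divalent copper and air, and protodeboronation or hydroxylation of the boronic acid, take over. The fallback replaces the oxidative boronic acid coupling by a non-oxidative aryl halide coupling. It sets out from 16 and 21 and comes back at 22. After the borylation of step 7, the pinacol boronate 17 would be treated in the same flask with CuI (10 mol %), 1,10-phenanthroline and KI in MeOH–H2O under air at 80 °C instead of periodate, giving the aryl iodide tert-butyl[6-(4-iodo-2,6-dimethoxyphenoxy)-2,3,4-trimethoxyphenoxy]dimethylsilane F1. F1 and phenol 21 would then be joined under argon with CuI (10 mol %), picolinic acid and anhydrous K3PO4 in DMSO at 80 °C. This is an Ullmann-type coupling through monovalent copper that is known for 2,6-disubstituted phenols. The silyl ether, flanked by two ortho substituents, should withstand the anhydrous base. The product is 22, and the same iodide would serve for 24 and 26.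

2. Step 17. Cleavage of all 26 methyl ethers may stop short, and the free pyrogallol-type rings may oxidise in air during isolation, leaving a mixture that cannot be purified as the free polyphenol. The fallback sets out from 29 and comes back at 30. After the BBr3 treatment and methanol quench, the crude polyphenol would not be isolated but acetylated directly (Ac2O, pyridine, DMAP, rt) to the hexacosaacetate of the target F2. F2 is stable in air and can be separated on silica from incompletely demethylated material. Acid-catalysed transesterification (HCl generated from AcCl in MeOH, 0 °C → rt, argon) then releases 30 with only volatile by-products.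

3. Step 3. Tin may be delivered to the terminal carbon instead of the oxygen-bearing carbon, and the sensitive ethynyl ether may decompose before it reacts. The fallback avoids the alkyne altogether; it sets out from 1 and comes back at 8. Phenol 1 would be O-vinylated by transvinylation with vinyl acetate ([Ir(cod)Cl]2, Na2CO3, toluene, 100 °C) to 2-(ethenyloxy)-1,3-dimethoxybenzene F3. F3 would be deprotonated at the vinyl alpha carbon (t-BuLi, THF, −78 → −30 °C; the ring carries only singly activated anisole-type C–H bonds) to give the vinyllithium 10. Quenching with Bu3SnCl gives 8, which can be purified before step 4.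

Further compounds
F1 | step 10 | tert-butyl[6-(4-iodo-2,6-dimethoxyphenoxy)-2,3,4-trimethoxyphenoxy]dimethylsilane | COc1cc(I)cc(OC)c1Oc1cc(OC)c(OC)c(OC)c1O[Si](C)(C)C(C)(C)C
F2 | step 17 | hexacosa-O-acetyl derivative of 30 | CC(=O)Oc1cc(OC(C)=O)c(Oc2cc(OC(C)=O)c(Oc3cc(OC(C)=O)c(OC(C)=O)c(OC(C)=O)c3Oc3cc(OC(C)=O)c(Oc4cc(OC(C)=O)c(OC(C)=O)c(OC(C)=O)c4Oc4cc(OC(C)=O)c(Oc5cc(OC(C)=O)c(OC(C)=O)c(OC(C)=O)c5Oc5cc(OC(C)=O)c(Oc6cc(OC(C)=O)c(OC(C)=O)c(OC(C)=O)c6Oc6cc(OC(C)=O)c(OC(C)=O)c(OC(C)=O)c6)c(OC(C)=O)c5)c(OC(C)=O)c4)c(OC(C)=O)c3)c(OC(C)=O)c2)c(OC(C)=O)c1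
F3 | step 3 | 2-(ethenyloxy)-1,3-dimethoxybenzene | COc1cccc(OC)c1OC=C
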